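**Plan**

- Retrosynthetic cuts, in order: with a phenylsulfanyl group placed on C2, the C2–C3 bond of the 33-membered ring; then the ester bond C1–O(C32); then the C17–C18 bond at the midpoint of the C3–C32 chain.
- Enabling feature: the ring carries one functional group only, the C1(=O)–O–C32 ester. This ester can therefore be made first between open-chain partners, and the C2 methylene next to C1 then serves as the carbon nucleophile that closes the ring onto C3. The C3–C32 tether is an unbranched C30 chain built of two identical C15 halves.
- Forward order: Kolbe dimerisation joins the two C15 halves (C17–C18); monobromination differentiates the chain ends; esterification sets C1–O; bromide is exchanged for iodide; enolate C-alkylation closes the only ring (C2–C3); Raney Ni removes sulfur.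
- Stereochemistry: the target has no stereocentre; the C2 centre formed in the ring closure is racemic and is erased in the last step.

Key step: step 5

Remark: atom numbers refer to the target, with C1 the lactone carbonyl carbon, C2–C32 the methylene chain and the ring oxygen on C32; the target is achiral, so no compound needs a stereodescriptor.

**Route**

Step 1
Reactants: 1 16-hydroxyhexadecanoic acid (2 equiv per product)
Product: 2 triacontane-1,30-diol
Conditions: NaOMe (0.1 equiv), MeOH, Pt anode and Pt cathode, undivided cell, constant current (ca. 0.25 A cm-2), 45–50 °C
Reagents that add atoms: none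
Why: Kolbe electrolysis, in which anodic decarboxylation of the carboxylate at Pt gives the primary 15-hydroxypentadecyl radical that dimerises to the C30 chain, the remote hydroxyl group being no more oxidisable than the methanol solvent that the carboxylate layer keeps away from the anode.

Step 2
Reactants: 2 triacontane-1,30-diol
Product: 3 30-bromotriacontan-1-ol
Conditions: 48% aq HBr (1.2 equiv), toluene, reflux
Reagents that add atoms: hydrogen bromide, Br
Why: Monobromination of an α,ω-diol with aqueous HBr in toluene (acid-promoted SN2 substitution of a primary alcohol), in which the bromo alcohol once formed is held back from a second substitution by its aggregation in the non-polar phase, so the mono-bromide should predominate over the dibromide.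

Step 3
Reactants: 3 30-bromotriacontan-1-ol; 4 2-(phenylsulfanyl)acetic acid (1.3 equiv)
Product: 5 30-bromotriacontyl 2-(phenylsulfanyl)acetate
Conditions: p-TsOH·H2O (5 mol%), toluene, reflux, Dean–Stark trap
Reagents that add atoms: none
Why: Fischer esterification of a primary alcohol, driven to completion by azeotropic removal of water in a solvent that dissolves the waxy alcohol, with the primary bromide and the aryl sulfide inert to the catalytic acid.

Step 4
Reactants: 5 30-bromotriacontyl 2-(phenylsulfanyl)acetate
Product: 6 30-iodotriacontyl 2-(phenylsulfanyl)acetate
Conditions: NaI (3 equiv), 2-butanone, reflux, dark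
Reagents that add atoms: sodium iodide, [Na+].[I-]
Why: Finkelstein halide exchange (SN2 at a primary carbon), pulled forward by precipitation of NaBr from the ketone solvent, under neutral conditions that leave the ester and the sulfide untouched.

Step 5
Reactants: 6 30-iodotriacontyl 2-(phenylsulfanyl)acetate
Product: 8 racemic 3-(phenylsulfanyl)oxacyclotritriacontan-2-one, via potassium 1-[(30-iodotriacontyl)oxy]-2-(phenylsulfanyl)ethen-1-olate 7 (not isolated)
Conditions: KN(SiMe3)2 (2 equiv), THF, 40–45 °C, 6 in THF added by syringe pump over ca. 12 h (final concentration ca. 1 mM); then aq NH4Cl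
Reagents that add atoms: none
Why: Intramolecular enolate C-alkylation, the closest known reaction type being the macrolide-forming cyclisation of ω-haloalkyl (phenylsulfanyl)acetates on shorter tethers: KN(SiMe3)2 removes a C2 proton, acidified by both the ester carbonyl and sulfur, and the soft potassium enolate 7 displaces iodide from C3 in an SN2 step. The 33-membered ring closes in the 33-exo-tet mode, the breaking carbon–iodine bond lying outside the ring being formed, and because the bond formation is irreversible it remains productive at the high dilution such a ring demands. The one new stereocentre, C2 of the target numbering (C3 in the lactone name), is under no control and forms as the racemate, which is harmless because step 6 removes it. The selectivity needed is intramolecular C-alkylation over intermolecular alkylation, Claisen self-condensation, O-alkylation and E2 loss of hydrogen iodide; slow addition of 6 into excess base keeps un-ionised ester and open-chain enolate at a very low stationary concentration, the sulfur-stabilised enolate is a weak base and a soft carbon nucleophile, and the hindered amide base deprotonates C2 far faster than it attacks the primary iodide. The unstrained polymethylene tether contributes only an entropic penalty.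

Step 6
Reactants: 8 racemic 3-(phenylsulfanyl)oxacyclotritriacontan-2-one
Product: 9 oxacyclotritriacontan-2-one (target)
Conditions: Raney Ni (W-2, washed to neutrality, excess), THF/EtOH, 25–50 °C
Reagents that add atoms: none
Why: Reductive desulfurisation with Raney Ni (hydrogenolysis of the carbon–sulfur bond by hydrogen adsorbed on the nickel), which replaces the phenylsulfanyl group at C2 by hydrogen, erases the C2 stereocentre and leaves the saturated lactone intact.

**Compound list**

1 | 16-hydroxyhexadecanoic acid | OCCCCCCCCCCCCCCCC(=O)O | starting material
2 | triacontane-1,30-diol | OCCCCCCCCCCCCCCCCCCCCCCCCCCCCCCO | intermediate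
3 | 30-bromotriacontan-1-ol | OCCCCCCCCCCCCCCCCCCCCCCCCCCCCCCBr | intermediate
4 | 2-(phenylsulfanyl)acetic acid | OC(=O)CSc1ccccc1 | starting material
5 | 30-bromotriacontyl 2-(phenylsulfanyl)acetate | O=C(CSc1ccccc1)OCCCCCCCCCCCCCCCCCCCCCCCCCCCCCCBr | intermediate
6 | 30-iodotriacontyl 2-(phenylsulfanyl)acetate | O=C(CSc1ccccc1)OCCCCCCCCCCCCCCCCCCCCCCCCCCCCCCI | intermediate
7 | potassium 1-[(30-iodotriacontyl)oxy]-2-(phenylsulfanyl)ethen-1-olate (enolate geometry not defined; not isolated) | [K+].[O-]C(=CSc1ccccc1)OCCCCCCCCCCCCCCCCCCCCCCCCCCCCCCI | intermediate
8 | 3-(phenylsulfanyl)oxacyclotritriacontan-2-one (racemic) | O=C1C(Sc2ccccc2)CCCCCCCCCCCCCCCCCCCCCCCCCCCCCCO1 | intermediate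
9 | oxacyclotritriacontan-2-one (lactone of 32-hydroxydotriacontanoic acid, no stereocentre) | O=C1CCCCCCCCCCCCCCCCCCCCCCCCCCCCCCCO1 | target

**Summary and risks**

Total step count: 6. Longest linear sequence: 6 steps (1 to 9).

Steps most likely to fail:

1. Step 5 (ring closure). The entropically costly 33-membered closure may be overtaken by intermolecular alkylation and oligomer formation, or the substrate may be consumed by base-induced loss of hydrogen iodide and Claisen-type condensation. The fallback moves the ring closure to the ester bond and uses only known chemistry. It sets out from 3 and comes back to the route at the target 9. Compound 3 is alkylated with the sodium salt of diethyl malonate (NaOEt, EtOH/THF, reflux) to give diethyl 2-(30-hydroxytriacontyl)propanedioate F1. Saponification (KOH, aq EtOH/THF, reflux) and acidification with HCl give 2-(30-hydroxytriacontyl)propanedioic acid F2, which loses carbon dioxide in refluxing pyridine to give 32-hydroxydotriacontanoic acid F3. Yamaguchi macrolactonisation follows: 2,4,6-trichlorobenzoyl chloride and Et3N in THF form 32-hydroxydotriacontanoic 2,4,6-trichlorobenzoic anhydride F4, which is added slowly to DMAP in refluxing toluene at high dilution and closes the same ring at C1–O to give 9.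

2. Step 1 (Kolbe dimerisation). The sparingly soluble C30 diol may coat and passivate the anode, and the radical may be diverted into two-electron oxidation or disproportionation instead of coupling. The fallback joins the two C15 halves without electrolysis. It sets out from 1 and comes back at 2. Acetylation of 1 (Ac2O, pyridine, then aqueous work-up) gives 16-acetoxyhexadecanoic acid F5. The Cristol–Firth variant of the Hunsdiecker reaction (HgO, Br2, CCl4, reflux) gives 15-bromopentadecyl acetate F6. Reductive homocoupling of the primary bromide (catalytic NiCl2(MeOCH2CH2OMe) and 2,2':6',2''-terpyridine, Mn powder, DMF, 40 °C) gives triacontane-1,30-diyl diacetate F7. Methanolysis (catalytic K2CO3, MeOH/THF, reflux) releases 2.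

3. Step 2 (monobromination). The phase behaviour that favours mono-substitution of shorter diols may not hold for the poorly soluble C30 diol, leading to over-bromination alongside unreacted diol. The fallback differentiates the chain ends by acylation and introduces iodine directly. It sets out from 2 and comes back at 6, bypassing 3 and 5. An excess of 2 is esterified with 4 (p-TsOH, toluene, reflux, Dean–Stark trap; unreacted diol recovered by crystallisation) to give 30-hydroxytriacontyl 2-(phenylsulfanyl)acetate F8. Appel-type iodination of the remaining primary alcohol (PPh3, iodine, imidazole, toluene, 40 °C) gives 6.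

Further compounds
F1 | step 5 | diethyl 2-(30-hydroxytriacontyl)propanedioate | CCOC(=O)C(C(=O)OCC)CCCCCCCCCCCCCCCCCCCCCCCCCCCCCCO
F2 | step 5 | 2-(30-hydroxytriacontyl)propanedioic acid | OC(=O)C(C(=O)O)CCCCCCCCCCCCCCCCCCCCCCCCCCCCCCO
F3 | step 5 | 32-hydroxydotriacontanoic acid | OC(=O)CCCCCCCCCCCCCCCCCCCCCCCCCCCCCCCO
F4 | step 5 | 32-hydroxydotriacontanoic 2,4,6-trichlorobenzoic anhydride | O=C(OC(=O)c1c(Cl)cc(Cl)cc1Cl)CCCCCCCCCCCCCCCCCCCCCCCCCCCCCCCO
F5 | step 1 | 16-acetoxyhexadecanoic acid | CC(=O)OCCCCCCCCCCCCCCCC(=O)O
F6 | step 1 | 15-bromopentadecyl acetate | CC(=O)OCCCCCCCCCCCCCCCBr
F7 | step 1 | triacontane-1,30-diyl diacetate | CC(=O)OCCCCCCCCCCCCCCCCCCCCCCCCCCCCCCOC(C)=O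
F8 | step 2 | 30-hydroxytriacontyl 2-(phenylsulfanyl)acetate | O=C(CSc1ccccc1)OCCCCCCCCCCCCCCCCCCCCCCCCCCCCCCO
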